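(The runs are simulated for substances that don't exist; the scatter is artificial.)

At early times the maple flask looked like a plain coupling: by 6.00 h the target stood at 36.7 % of the starting material charged.

| flask | starting material | coupling partner | second substrate | third substrate | temperature | remark | time |
|---|---|---|---|---|---|---|---|
| maple | 0.58 M | 1.05 equiv | 0.20 equiv | 1 equiv | 70 °C | the very flask that is asked about, followed so far |  |
| ash | 0.58 M | 1.05 equiv | 0.20 equiv | 1 equiv | 65 °C | run made earlier |  |
| flask | 0.58 M | 1.05 equiv | 0.200 equiv | 1.00 equiv | 70 °C |  | 2.0 d |

| run | time / h | target / % | starting material / % |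
|---|---|---|---|
| maple | 6.00 | 36.7 | 42.7 |
| maple | 12.0 | 28.6 | 40.3 |
| maple | 20.0 | 21.5 | 40.1 |
| maple | 25.0 | 18.0 | 40.9 |
| maple | 30.0 | 15.7 | 40.6 |
| maple | 40.0 | 12.1 | 41.6 |
| ash | 6.00 | 40.4 | 45.1 |
| ash | 12.0 | 36.5 | 41.8 |
| ash | 20.0 | 31.5 | 39.6 |
| ash | 25.0 | 27.7 | 38.6 |
| ash | 30.0 | 25.9 | 38.2 |
| ash | 40.0 | 21.4 | 37.7 |

(standard deviation of a reading: 0.3 percentage points)

- removed target is counted in
- additions bring no volume worth counting

- Friday's: at 2.0 d take out 90 % of the target then present, then wait 25 h
- Sunday's: change nothing and wait 25 h more
- Thursday's: at 2.0 d add coupling partner, 100 % of the amount charged, then wait 25 h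
- Wednesday's: at 2.0 d raise the temperature by 20 K, then wait 25 h

1. target, in percent of the starting material first charged, at 2.0 d
2. what to do for the largest gain in target; "none" if nothing gains more than 2 percentage points (Friday's / Sunday's / Thursday's / Wednesday's / none)
3. target present, with what was taken out counted in, in percent of the starting material first charged, after Friday's
4. target present, with what was taken out counted in, in percent of the starting material first charged, after Thursday's

My bench rule was to count turnovers: one coupling partner per starting material, so 1.05 equiv of partner looked like enough for full conversion. The maple readings refused this: by 40.0 h the target had fallen to 12.1 % while the starting material stood at 41.6 %. So I counted the other claimants, supposing that each second and third substrate also takes one partner per turnover. Their charges together, divided by the partner charged, gave 1.14. That ratio is above one, and there the rule stopped working, since these two substrates could ask for more partner than was charged.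

The free partner of the maple flask came to −0.150 equiv, meaning the partner charged minus the charges of the second and third substrate. Being negative, it marked the partner to me as the limiting reagent of that flask, and I expected the target to go on falling. Carrying its fall from 20.0 h to 40.0 h forward gave me 9.61 % at 2.0 d. With Thursday's addition counted in, I reckoned the free partner at 0.900 equiv, above the 0.537 equiv of starting material and target seen at the last maple reading. That reading left 46.3 % of the starting material charged unaccounted for, and I counted none of it. So I chose Thursday's and committed to about 53.7 % of target after it.

The forecast gave 10 % at 2.0 d, 9.6 % after Friday's and 18 % after Thursday's, lower than my figure, and called Thursday's “the best option but uncertain”.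

The simulation of the asked flask gave 9.74 % at 2.0 d, 9.96 % after Friday's and 55.4 % after Thursday's, a gain of 46 percentage points, so the best choice was Thursday's.

    starting material + coupling partner ⇌ target (K = 15.0 M⁻¹, k = 0.0240 M⁻¹ min⁻¹, Ea = 78.0 kJ mol⁻¹, ΔH = −67.0 kJ mol⁻¹)
    second substrate + coupling partner → second product (k = 0.380 M⁻¹ min⁻¹, Ea = 76.0 kJ mol⁻¹)
    third substrate + coupling partner → third product (k = 0.0150 M⁻¹ min⁻¹, Ea = 62.0 kJ mol⁻¹)
    starting material ⇌ dormant form (K = 1.20, k = 0.00140 min⁻¹, Ea = 119 kJ mol⁻¹, ΔH = −26.0 kJ mol⁻¹)
    (constants at 70 °C)

The neighbour flask kept the recipe but held 0.250 equiv of third substrate, so its free partner came to 0.600 equiv, which is positive. At 48.0 h that neighbour flask held 42.1 % of target, against 9.74 % in the asked flask. Its third substrate stood at 0.794 % of its charge, and 17.3 % of its partner charge remained. In that neighbour flask, target and remaining partner together came to 0.602 equiv.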